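One ratio divides two chemists reading the ochre run: target at its last reading over what that flask could have held by then.

| flask | substrate | free catalyst | remark | time |
|---|---|---|---|---|
| red | 0.51 M | 2.9 mM | run made earlier |  |
| green | 0.51 M | 5.1 mM | run made earlier |  |
| violet | 0.51 M | 7.2 mM | run made earlier |  |
| ochre | 0.33 M | 10 mM | run made earlier |  |
| south | 0.15 M | 10 mM |  | 2.0 min |
| east | 0.25 M | 2.5 mM |  | 2.0 min |
| north-east | 0.12 M | 10 mM |  | 2.0 min |
| south-east | 0.51 M | 10 mM |  | 2.0 min |
| north-west | 0.12 M | 5.0 mM |  | 2.0 min |

| run | time / s | target / % | substrate / % |
|---|---|---|---|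
| red | 12.0 | 5.3 | 11.8 |
| red | 25.0 | 6.7 | 5.0 |
| red | 40.0 | 7.5 | 2.5 |
| red | 50.0 | 8.2 | 2.0 |
| red | 60.0 | 9.0 | 1.3 |
| green | 12.0 | 8.7 | 10.2 |
| green | 25.0 | 10.9 | 3.6 |
| green | 40.0 | 13.0 | 1.3 |
| green | 50.0 | 13.2 | 1.8 |
| green | 60.0 | 13.5 | 0.6 |
| violet | 10.0 | 12.1 | 11.6 |
| violet | 15.0 | 13.6 | 7.0 |
| violet | 30.0 | 16.0 | 3.2 |
| violet | 40.0 | 17.1 | 0.3 |
| violet | 60.0 | 16.6 | 0.8 |
| ochre | 10.0 | 21.1 | 15.3 |
| ochre | 15.0 | 23.9 | 8.6 |
| ochre | 30.0 | 28.5 | 2.1 |
| ochre | 60.0 | 28.2 | 0 |

(readings scatter by 0.5 percentage points)



- the flasks by amount of target, in percent of the substrate charged, highest first, at 2.0 min (south / east / north-east / south-east / north-west)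
- the amount of target, in percent of the substrate charged of the flask you put first, at 2.0 min
- the amount of target, in percent of the substrate charged of the flask you put last, at 2.0 min

The first chemist, who made the forecast, sees that “target plateaus at low yield”. In the ochre run, target reads 28.5% at 30.0 s and 28.2% at 60.0 s, a difference of 0.3 percentage points, under the scatter of 0.5 points. The forecast gives north-east > south > north-west > south-east > east, with 48% in north-east and 12.7% in east.

The second chemist objects that the flat pair hides a loss. At 30.0 s the ochre run still held 2.1% of substrate, and if we generously count that as target, 30.6% was due. The ratio of that to the last reading is 1.09. If target is lost in proportion to itself, its logarithm falls on a straight line, so no integration is needed: the logarithm of the ratio over 30.0 s gives the slope 0.163 /min. From that slope comes the drain half-life, the time in which standing target would halve: 4.24 min. It is a rough reading, because the gap of 2.4 points stands not far above the scatter.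

My own reckoning follows the second chemist and differs from the forecast. Let the forecast's plateau stand at 60.0 s, when the ochre run read 0% of substrate, and drain it until 2.0 min. That multiplies it by 0.849, which puts north-east at 40.8%.

The simulation gives north-east > south > north-west > south-east > east, the forecast's order, with 41.6% in north-east and 12.6% in east. The forecast's low stands, but its top lies 6.4 points too high. That 48% is what one gets first order to completion through the last reading of the ochre run. The first chemist's view has its region: north-east holds 47.9% at 1.00 min, with 0.437% of substrate left.

    2 substrate → self-condensation product (k = 0.550 /M/s)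
    substrate + free catalyst → catalyst intermediate (k = 7.54 /M/s)
    target ⇌ isomer of the product (K = 3.16, k = 0.00274 /s)
    catalyst intermediate ⇌ free catalyst + target (K = 44.7 M, k = 3.46 /s)

From 1.00 min to 2.00 min, north-east falls from 47.9% to 41.6% of target while isomer of the product rises from 6.71% to 13.5%: kinetic against thermodynamic control. The reading time is part of the answer in north-east: target stands at 41.6% at 2.0 min and at 13.8% at 20.0 min. East stays low mainly because of the self-condensation of substrate: the run without that step gives 69.0% of target in east against 12.6% with it. Read north-east at 8.0 min instead, and the drain half-life gives 15.3%. The computed flask holds 21.0% of target beside 34.1% of isomer of the product, so the reckoning that served at 2.0 min reads low this far out.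

(The earlier runs and the new flask are simulated from invented constants.)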